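**One step.** In a one-step world substrate falls by a first-order law, so the fraction left, c(substrate) over its charge, shrinks by equal factors in equal times, and the charge does not enter.

**The decision.** The flask takes 1.5 M where the south run took 2.1 M, and the question is whether 2.5 d can stand or has to be lengthened.

| flask | substrate | remark | time |
|---|---|---|---|
| south | 2.1 M | run made earlier |  |
| flask | 1.5 M |  | 2.5 d |

south run (percent of the substrate charged)

| time / h | isomer of the product / % | target / % |
|---|---|---|
| 12.0 | 2.2 | 28.3 |
| 25.0 | 4.2 | 49.4 |
| 40.0 | 5.3 | 65.3 |
| 50.0 | 5.5 | 71.5 |

(readings scatter by 0.3 percentage points)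

- target is meant together with its crystals
- solid, in amounts per volume of the solution: crystals
- the numbers in the tables scatter by 0.3 percentage points (one standard deviation)
- steps that have been proposed: substrate <-> target; substrate <-> isomer of the product; target <-> isomer of the product; crystals <-> target; substrate -> decomposition product

1. ratio of isomer of the product to target at 50 min
2. ratio of isomer of the product to target at 2.5 d
3. which of isomer of the product and target there is more of at 2.5 d

**Loss constant.** Counting as substrate whatever is neither target nor isomer, the south run leaves 69.5% at 12.0 h and 23.0% at 50.0 h. From the last reading the loss constant k is 0.0294 h⁻¹: minus the natural logarithm of the fraction left, divided by the time. The first reading gives 0.0303 h⁻¹.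

**Own reckoning.** Carried to the flask, k leaves 17.1% at 2.5 d, less substrate than the south run held at its last reading, so the time stays. The isomer-to-target ratio, a selectivity factor, reads 0.0777 at the first reading and 0.0769 at the last. Splitting the converted fraction by the last ratio gives 77.0% target and 5.92% isomer.

**The forecast.** It gives 0.09 at 50 min, 0.08 at 2.5 d and target ahead, saying “Correcting for this return, the early ratio is about 0.09”. That early value stands above the first reading's ratio.

**The flask.** The ratio is 0.0737 at 50 min and 0.0767 at 2.5 d, with target ahead, 77.2% against 5.92%.

    substrate ⇌ target (K = 2.90, k = 8.10 × 10⁻⁶ s⁻¹)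
    substrate ⇌ isomer of the product (K = 2.80, k = 5.90 × 10⁻⁷ s⁻¹)
    target ⇌ isomer of the product (k = 3.60 × 10⁻⁷ s⁻¹)
    crystals ⇌ target, rate k4*(cs4 - [target]) while solid is left; crystals form when [target] > cs4 (solubility = 18.0 mM, k = 6.60 × 10⁻⁵ s⁻¹)
    substrate → decomposition product (k = 2.20 × 10⁻⁹ s⁻¹)

The flask keeps 17% of its substrate, a loss constant of 0.0295 h⁻¹ against the carried 0.0294 h⁻¹. The neighbour flask, charged with 0.90 M, keeps 17%, which gives 0.0295 h⁻¹. The reaction of substrate to isomer, both ways, is the largest single effect on the flask's early ratio: with that reaction taken out, the ratio at 50 min falls from 0.0737 to 5.38 × 10⁻⁴.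

Readings and results come from a simulation on assumed constants.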